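Early on I watch how fast the solid substrate leaves in the two earlier runs; the flasks, readings and questions are these.

in all of them: solid substrate 0.39 M; gas 17 mM (held)
- red: second substrate 1 equiv; third substrate 2.5 equiv; temperature 55 °C; run made earlier
- amber: second substrate 1 equiv; third substrate 4.5 equiv; temperature 70 °C; run made earlier
- Thursday's: second substrate 1.00 equiv; third substrate 1.20 equiv; at 80 °C throughout; time 20 d
- Wednesday's: second substrate 1.00 equiv; third substrate 5.00 equiv; at 60 °C until 4.0 d, from then on at 80 °C; time 20 d

| run | time / d | target / % | solid substrate / % |
|---|---|---|---|
| red | 1.25 | 3.7 | 90.6 |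
| red | 4.00 | 24.0 | 70.3 |
| red | 6.00 | 35.2 | 58.1 |
| red | 10.0 | 64.6 | 29.7 |
| red | 15.0 | 97.1 | 0.2 |
| amber | 0.625 | 3.6 | 93.9 |
| amber | 1.25 | 7.1 | 90.3 |
| amber | 2.50 | 16.5 | 81.4 |
| amber | 5.00 | 37.9 | 61.9 |
| amber | 10.0 | 73.5 | 26.5 |

(readings scatter by 1 percentage point)

* the winner by amount of target, in percent of the solid substrate charged; "neither" if no more than 2 percentage points parts them (Thursday's / Wednesday's / neither)
* how much target is there at the end, in percent of the solid substrate charged: Thursday's
* how much target is there at the end, in percent of the solid substrate charged: Wednesday's

- given per volume of solution although it is solid: solid substrate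
- the numbers in the tables scatter by 1 percentage point (one standard deviation)
- at the start none of the gas is in solution
- at the start none of the solid substrate is in solution
- what has only dissolved of solid substrate counts as not reacted

The first rung is the wait of what has dissolved. In the red run, 5.7 percentage points of the charge is neither solid substrate nor target at 4.00 d, and the solid substrate leaves at 0.0703 /d up to 10.0 d, so a dissolved portion waits about 0.811 d.

The next rung is the amber run's 0.0735 /d, which I carry as the feed: the fraction of the charge leaving the solid per day. This reading stands a factor of 1.05 above the red run's, and the two runs differ in both temperature, 55 °C against 70 °C, and third substrate. At that feed one charge takes 13.6 d, and a dissolved pool with the red run's wait turns over about 16.8 times in that span, so in these two runs I call going into solution the rate-limiting step.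

The top rung is the asked 20 d, which holds 1.47 charges. Wednesday's cool 4.0 d at 60 °C lies between the temperatures of the two earlier runs, whose feeds differ by 0.00320 /d, far less than either, so I expect the cool start to cost Wednesday's little. By this count, Thursday's and Wednesday's each have 6.40 d left after one charge, at 80 °C, hotter than either earlier run. I reckon that neither flask leads by more than 2 points, with target near the red run's final sum of target and solid substrate, 97.3%, less whatever those days take.

The forecast says neither, with Thursday's at 97% (85% to 100%) and Wednesday's at 98% (92% to 100%), since “both flasks finish within about 15 d”.

Thursday's ends at 90.6% and Wednesday's at 91.1%, 0.50 points apart, so neither wins; at 20.0 d, Thursday's holds 0% solid substrate and 9.39% over-reaction product, Wednesday's 0% and 8.92%.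

    third substrate + partner → third product (k = 0.710 /M/h, Ea = 63.0 kJ/mol)
    gas ⇌ partner, rate k2*(csat - [partner]) (kL = 4.50 /h)
    starting material + partner → target (k = 5.40 /M/h, Ea = 76.0 kJ/mol)
    second substrate + partner → second product (k = 0.170 /M/h, Ea = 66.0 kJ/mol)
    target → over-reaction product (k = 2.50 × 10⁻⁵ /h, Ea = 123 kJ/mol)
    solid substrate ⇌ starting material, rate k6*(cs6 - [starting material]) while solid is left; crystals form when [starting material] > cs6 (solubility = 0.200 M, k = 0.00630 /h)
    (constants at 60 °C)

The feed leaves 26.5% of Thursday's solid substrate at 10.0 d, where 23.6% stands. Read at 5.0 d, Wednesday's should hold 63.3% solid substrate by the feed, and it holds 63.5%.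

The numbers in the tables are calculated from invented constants; scatter was added.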